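Picture the feed as a tap and the uptake as a drain, and ask at what fraction of the charge the two balance.

- Wednesday's: substrate 0.050 M (fed, over 3.0 h); partner 0.10 M; initiator 0.50 mM; the very flask that is asked about, followed so far
- flask: substrate 0.050 M (fed, over 3.0 h); partner 0.100 M; initiator 0.50 mM; time 3.0 h

Wednesday's run (percent of the substrate charged)

| time / min | substrate / % | target / % |
|---|---|---|
| 10.0 | 5.4 | 1.0 |
| 20.0 | 7.7 | 1.6 |
| 25.0 | 9.8 | 3.0 |
| 40.0 | 14.7 | 8.5 |

(each reading ± 1 percentage point)

- part of the substrate gone at 3.0 h
- the target standing at 3.0 h, as a percentage of the substrate charged
- amount of target if the flask were left three thousand times as long, in percent of the substrate charged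

- percentages count the whole charge, also what has not yet gone in

We read the table down, taking substrate as a fraction of the charge. In the first row the feed has put in 0.0556 and 5.40% stands, so the two are level within the scatter of 1 percentage point. In the last row 0.222 has gone in and 14.7% stands, so 0.0752 has reacted. The target column reads 8.50% in that row, within the scatter of the reacted fraction, so we count reacted substrate as target.

Adding the substrate column over time, row to row, gives an area of 3.20 min. Reacted fraction over area is the uptake constant, pseudo-first-order in substrate, and we read it as 0.0235 /min. Feed rate over this constant gives 0.236, the standing level, the fraction of the charge at which uptake equals feed. Its logarithm to base ten is −0.626.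

The lag, one over that constant, is 42.6 min, shorter than the feed time 3.0 h, so we expect substrate to stand near that level at the end of the feed. Our own reckoning is therefore 76.4% gone, with the same figure for target. Once the feed stops, we expect target to close on the charge for as long as the initiator lasts.

The forecast gives 75% gone, 69% target and 90% in the long run, and reckons that with a constant uptake “substrate would level off near 20–25 % of the charge”. We agree on the level and part on the target, which it puts below conversion.

The flask gives 76.0% gone, 76.0% target and >99.9% in the long run.

    initiator → 2 initiating radical (k = 2.50 × 10⁻⁵ /s)
    substrate + initiating radical → chain carrier (k = 10000 /M/s)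
    partner + chain carrier → target + initiating radical (k = 63000 /M/s)
    2 chain carrier → ended chains A (k = 6.00 × 10⁷ /M/s)
    2 initiating radical → ended chains B (k = 7.00 × 10⁶ /M/s)

In the flask, substrate stands at 24.0% at 3.00 h, against the level of 0.236 we read from Wednesday's run, because the step to ended chains B holds the initiating radical down while the run stops at its set length. Without that step conversion reaches >99.9%, and ten times as long gives 100%. The neighbour flask with 0.0020 M of initiator carries twice the initiating radical of the flask at 3.00 h, so we take half the logarithm of the initiator ratio, 0.301, off −0.626. That gives a level of 0.118, and that neighbour flask has 12.3% substrate standing at 3.00 h.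

The earlier runs and the new flask were generated by integration on assumed constants, noise included.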